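## The problem

Numbering used throughout: C1 is the methyl-bearing ring-fusion carbon, C2 and C3 the CH2 groups of the five-membered ring, C4 the isopropyl carbinol, C5 the ring-fusion CH, C6 the acyloxy CH, C7 a CH2, C8 the methyl carbinol, C9 the CHOH and C10 a CH2. Ring A is the cyclopentane C1–C5 and ring B the cycloheptane C1, C5–C10.

Target 17 is a trans-fused hydroazulene of the daucane family. It has six stereocentres: four contiguous ones around the ring fusion (C4, C5, C1, C6; C1 quaternary) and a trans-diol at C8/C9 on the far side of ring B. C1 has no neighbour to lean on when it is made, so it has to come from a chiral reagent or catalyst. After that the substrate can take over: C1 can direct C5, C5 can direct C6 and C4, and the angular methyl group can decide the face of any chemistry at C8=C9. The tertiary C4 carbinol dehydrates under strong acid and would undergo retro-aldol cleavage if C6 were ever a ketone. The hindered aryl ester and the free phenol do not tolerate strong base or organometallic reagents, so they must arrive late. The feature that opens the structure is the C4–C5–C1 triad. With C4 at the ketone level, C4(=O)–C5=C1(Me) is 3-methylcyclopentenone, whose β-carbon C1 can accept C10 as a nucleophile and whose α-carbon C5 can then take C6 as an aldehyde. The C5/C6 relation in 17 is that of an anti aldol, and the adjacent carbinols C8 and C9 can be two carbonyl carbons that are joined afterwards.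

## Retrosynthesis

Phenol and diol. Target 17 is taken back to its benzyl ether 16, so that the phenol is masked during acylation and oxidation and is freed by a neutral hydrogenolysis. In 16 the C8–O bond is cut (water as nucleophile) to give epoxide 15, and removal of the epoxide oxygen gives alkene 14. The C9 oxygen lies on the face of H-5 and the C8 oxygen on the face of the angular methyl. That is the outcome of epoxidation from the face away from the methyl group followed by opening at the tertiary carbon with inversion. A dihydroxylation would give the cis-diol, and a methyl addition to a C8 ketone would need a C9-oxygenated ketone that no simple ring closure provides. Compound 14 has two stereocentres fewer and a single alkene. The forward steps must be face-selective in the epoxidation and must open the epoxide at C8 without harming the ester or the C4 carbinol.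

Ester. Compound 14 is cut at the ester C–O bond into diol 12 and acid chloride 13. Acylating late keeps the aryl ester away from organometallic and low-valent titanium reagents. Diol 12 is a C15 compound with four stereocentres. The forward reaction must acylate the secondary C6 hydroxyl in the presence of the tertiary C4 hydroxyl, which the difference in hindrance should allow.

Ring B. Diol 12, through its silyl ether 11, is cut at C8=C9 to keto aldehyde 10. This is the only bond of ring B whose two ends can both be carbonyl carbons, and its closure creates no stereocentre. A cut at C6–C7 or C1–C10 would form a bond at a stereocentre inside a seven-membered transition state. Compound 10 is monocyclic and already holds C1, C4, C5 and C6 in their final configuration. The forward reaction is a reductive carbonyl coupling that must close a seven-membered ring in the presence of a free tertiary alcohol and a silyl ether.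

C4. Compound 10 comes from bis-acetal 9 by unmasking, and 9 is cut at the C4–isopropyl bond to ketone 8. Bringing the isopropyl group in as a nucleophile keeps C4 as the carbonyl that activates C5 and C1 in the step before. A route that carried the carbinol from the start would lose that activation. The side chain on C5 shields one face of the ketone, so the reagent is expected to enter from the face of H-5 and to place the hydroxyl cis to the C6 arm, as in 17. The reaction has to be an addition, not an enolisation or reduction, which calls for an organocerium reagent.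

C1–C10 and C5–C6. Ketone 8 is the silyl ether of aldol 7. In 7 the two bonds that flank the ring-fusion pair are cut together, C1–C10 and C5–C6. This gives 3-methylcyclopent-2-en-1-one 5, the acetal-bearing Grignard reagent 2 (C10–C9) and the ketal-bearing aldehyde 4 (C6–C7–C8 with the C8 methyl). A cut of only one of these bonds would leave a 2- or 3-substituted cyclopentanone that is no easier to make in enantioenriched form. The double cut reduces a compound with three contiguous stereocentres to three achiral pieces of five, three and five skeletal carbons (ring A with its methyl, C10–C9, and C6–C8 with the C8 methyl). The forward reaction needs a chiral catalyst for the face of C1, entry of the aldehyde anti to the larger C1 substituent and an anti-selective aldol. The two acetals are spectators that later become the C8 and C9 carbonyl groups.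

Fragments. Reagent 2 is made from bromide 1 and magnesium. Aldehyde 4 is made from the commercial ester 3 by partial reduction.

## Roads not taken

Alternative 1: The cut runs through C1–C10 and C7–C8 and unravels ring B into the siloxydiene A2 (C1=C5–C6=C7 on a cyclopentene that already carries the protected C4 carbinol, available from a chiral-pool monoterpene alcohol) and the vinyldiazoacetate A3 (C8–C9–C10). In the forward direction Rh2(DOSP)4 turns A3 into a vinylcarbenoid that cyclopropanates the C6=C7 enol ether, and the cis-divinylcyclopropane rearranges through a boat transition state to the cycloheptadiene A1. Its merits are real. Ring B and the quaternary centre are made in one catalytic operation, C6 and C9 are both oxygenated, and the C4 carbinol is bought rather than made, so no hindered ketone addition is needed. In ring construction and in the handling of C4 it is better than the route chosen here, which needs a separate ring closure and an organocerium step. Its weak points lie elsewhere. The Cope step must form a bond to a fully substituted C1, so one substituent of C1 points into the boat, which is the situation in which divinylcyclopropanes rearrange slowly or not at all. The chiral catalyst and the C4 stereocentre must also match. In addition A1 is far from 17 in oxidation pattern: C5 is sp2 and the trans ring fusion is still to be set, C6 is at the ketone level, and the C8 ester has to become a methyl group next to a new tertiary hydroxyl. Against the shorter ring construction the chosen plan sets the fact that every carbon arrives at its final oxidation level, with C6 already a carbinol of the right configuration and the C8 methyl in place.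

Alternative 2: The cut is C4–C5, which opens ring A to the cycloheptanone A5 with an isopropyl ketone side chain on the quaternary C1. In the forward direction a reversible intramolecular aldol of the C5 enolate onto the side-chain ketone closes the cyclopentane and gives the trans-fused hydroxy ketone A4. Here C4 and C5 are set together relative to C1 under thermodynamic control, without protecting groups, and the C6 ketone sits where the C6 carbinol is needed. In the control of C4 and C5 this road is better than the chosen one, which depends on kinetic selectivity in two separate steps. Its weak points are three. A tertiary aldol onto a hindered isopropyl ketone is thermodynamically marginal and prone to retro-aldol cleavage and dehydration. Compound A5 needs its own asymmetric construction of the quaternary centre. Above all, ring B of A4 is bare from C7 to C10, so the C8 methyl carbinol and the C9 hydroxyl would have to be introduced at unactivated carbons in a long sequence starting from the C6 ketone. The chosen plan sets against the self-correcting aldol the fact that C6, C8, C9 and the C8 methyl come in with the fragments.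

Alternative 3: The cuts are C1–C5 and C6–C7, which open both rings to the acyclic siloxyvinylcyclopropane ynone A7. In the forward direction a cationic rhodium catalyst such as [Rh(BINAP)]SbF6 joins the vinylcyclopropane (C1=C10 with C9, C8, C7) and the tethered alkyne (C5≡C6) in a (5+2) cycloaddition to the bicyclic dienone A6. Both rings form in one atom-economic step, the C9 oxygen and the C8 methyl are in place, and the number of steps to the bicycle is lower than in the chosen route. In these respects it is the better road. The difficulties are the quaternary C1 and what comes after. C1 would be formed from a trisubstituted alkene terminus, which slows such cycloadditions and leaves the enantiocontrol unsecured. Compound A6 has no oxygen at C6, which is the β-carbon of an enone, and none at C8, which is a methine. The C5 stereocentre and the C4 carbinol would still have to be set on a cross-conjugated system. The chosen plan sets against the one-step bicycle the fact that C1, C5 and C6 are fixed together with the C6 oxygen, and that only standard operations follow.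

Key step: step 3

Assumption: the antipode of the chiral carbene ligand that delivers the CH2 group to the Si face of the β-carbon of 5, giving the (R) quaternary centre, is taken as available, since such ligands are made from either enantiomer of their parent amine.

## Route

Step 1
Reactants: 1 2-(bromomethyl)-1,3-dioxolane
Product: 2 (1,3-dioxolan-2-ylmethyl)magnesium bromide (titrated THF solution, used directly)
Conditions: Mg turnings (I2-activated), THF, 25–30 °C
Reagents that add atoms: magnesium, [Mg]
Why: Grignard formation by magnesium insertion into a primary C–Br bond; the reagent is a known one, and keeping the temperature at or below 30 °C avoids β-elimination of the acetal oxygen.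

Step 2
Reactants: 3 ethyl 2-(2-methyl-1,3-dioxolan-2-yl)acetate
Product: 4 2-(2-methyl-1,3-dioxolan-2-yl)acetaldehyde
Conditions: DIBAL-H, CH2Cl2, −78 °C; then MeOH, aq. Rochelle salt
Reagents that add atoms: none
Why: Partial reduction of an ester with DIBAL-H; the tetrahedral aluminium hemiacetal, held by a ketal oxygen, persists at −78 °C and collapses to the aldehyde only on quenching. Aldehyde 4 is used at once because β-ketal aldehydes oligomerise on standing.

Step 3
Reactants: 5 3-methylcyclopent-2-en-1-one; 2 (1,3-dioxolan-2-ylmethyl)magnesium bromide; 4 2-(2-methyl-1,3-dioxolan-2-yl)acetaldehyde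
Product: 7 (2S,3R)-3-(1,3-dioxolan-2-ylmethyl)-2-[(1S)-1-hydroxy-2-(2-methyl-1,3-dioxolan-2-yl)ethyl]-3-methylcyclopentan-1-one, via bromomagnesium enolate 6 (not isolated)
Conditions: Cu(OTf)2 (5 mol %), chiral imidazolinium salt (carbene precursor, 6 mol %), Et2O, −30 °C, slow addition of 2; then 4 in THF, −78 → −40 °C; aq. NH4Cl
Reagents that add atoms: none
Why: The Grignard reagent deprotonates the imidazolinium salt and reduces the copper salt to a chiral carbene complex of monovalent copper; transmetalation, π-complexation of the magnesium-activated enone, oxidative addition to a trivalent copper intermediate and reductive elimination form C1–C10 and release enolate 6, regiodefined at C5. The closest known reaction type is the copper–carbene-catalysed conjugate addition of Grignard reagents to 3-substituted cycloalkenones with aldol trapping of the magnesium enolate, and only the acetal-bearing CH2 nucleophile is new to it. No ring is closed. C1 is set by the catalyst, whose ligand antipode is chosen for Si-face delivery and which must outrun 1,2-addition, a demand that slow addition of 2 supports. C5 is set by C1, because aldehyde 4 should approach the enolate on the face of the methyl group, anti to the larger, β-branched CH2–dioxolane arm. C6 is set by the closed chair transition state of the ring-locked (E)-enolate, which places the aldehyde substituent equatorial and gives the anti aldol. The THF added with 4 saturates magnesium so that the acetal oxygens of the arm do not steer the aldehyde to their own face, and holding the aldolate at −40 °C lets retro-aldol equilibration favour the same anti, trans chelate. Both acetals are inert to these events, and the buffered quench avoids dehydration of the β-hydroxy ketone.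

Step 4
Reactants: 7 (2S,3R)-3-(1,3-dioxolan-2-ylmethyl)-2-[(1S)-1-hydroxy-2-(2-methyl-1,3-dioxolan-2-yl)ethyl]-3-methylcyclopentan-1-one
Product: 8 (2S,3R)-2-[(1S)-1-{[tert-butyl(dimethyl)silyl]oxy}-2-(2-methyl-1,3-dioxolan-2-yl)ethyl]-3-(1,3-dioxolan-2-ylmethyl)-3-methylcyclopentan-1-one
Conditions: TBSOTf, 2,6-lutidine, CH2Cl2, −78 °C
Reagents that add atoms: tert-butyldimethylsilyl triflate (TBSOTf), CC(C)(C)[Si](C)(C)OS(=O)(=O)C(F)(F)F
Why: Silyl ether formation on a hindered secondary alcohol with a silyl triflate; at −78 °C and with a slight excess of reagent the hydroxyl reacts far faster than the acetals, and the hindered base does not provoke retro-aldol cleavage. The ether blocks alkoxide chemistry in step 5 and adds bulk on the C6 side of the ketone.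

Step 5
Reactants: 8 (2S,3R)-2-[(1S)-1-{[tert-butyl(dimethyl)silyl]oxy}-2-(2-methyl-1,3-dioxolan-2-yl)ethyl]-3-(1,3-dioxolan-2-ylmethyl)-3-methylcyclopentan-1-one
Product: 9 (1R,2S,3R)-2-[(1S)-1-{[tert-butyl(dimethyl)silyl]oxy}-2-(2-methyl-1,3-dioxolan-2-yl)ethyl]-3-(1,3-dioxolan-2-ylmethyl)-3-methyl-1-(propan-2-yl)cyclopentan-1-ol
Conditions: iPrMgCl, CeCl3 (anhydrous), THF, −78 → −20 °C; aq. NH4Cl
Reagents that add atoms: isopropylmagnesium chloride, CC(C)[Mg]Cl
Why: Organocerium addition to a hindered, enolisable ketone; the weakly basic cerium reagent suppresses enolisation, β-hydride reduction and elimination of the β-siloxy group. The nucleophile should enter C4 on the face of H-5, anti to the bulky side chain on the adjacent C5, so the new hydroxyl lies cis to the C6 arm and to the C1 methyl group, as in 17.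

Step 6
Reactants: 9 (1R,2S,3R)-2-[(1S)-1-{[tert-butyl(dimethyl)silyl]oxy}-2-(2-methyl-1,3-dioxolan-2-yl)ethyl]-3-(1,3-dioxolan-2-ylmethyl)-3-methyl-1-(propan-2-yl)cyclopentan-1-ol
Product: 10 2-[(1R,2S,3R)-2-[(1S)-1-{[tert-butyl(dimethyl)silyl]oxy}-3-oxobutyl]-3-hydroxy-1-methyl-3-(propan-2-yl)cyclopentyl]acetaldehyde
Conditions: PPTS, acetone/H2O, 55 °C
Reagents that add atoms: water, O
Why: Acid-catalysed acetal hydrolysis with a weak acid in wet acetone; both dioxolanes are removed while a hindered secondary TBS ether and a tertiary alcohol are expected to persist. Compound 10 may sit partly as the hemiketal between the C4 hydroxyl and the C8 ketone, which is in equilibrium with the open form and of no consequence.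

Step 7
Reactants: 10 2-[(1R,2S,3R)-2-[(1S)-1-{[tert-butyl(dimethyl)silyl]oxy}-3-oxobutyl]-3-hydroxy-1-methyl-3-(propan-2-yl)cyclopentyl]acetaldehyde
Product: 11 (3R,3aS,4S,8aR)-4-{[tert-butyl(dimethyl)silyl]oxy}-6,8a-dimethyl-3-(propan-2-yl)-1,2,3,3a,4,5,8,8a-octahydroazulen-3-ol
Conditions: TiCl3(DME)1.5, Zn–Cu, DME, reflux, slow addition of 10
Reagents that add atoms: none
Why: Intramolecular McMurry coupling of a 1,7-keto aldehyde; electron transfer from low-valent titanium joins C8 and C9 as a titanium-bound pinacolate, which is deoxygenated on the metal to the C8=C9 alkene. Slow addition favours the seven-membered ring over oligomers, no stereocentre is formed, and excess reagent allows for the free tertiary hydroxyl, which is not activated towards deoxygenation.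

Step 8
Reactants: 11 (3R,3aS,4S,8aR)-4-{[tert-butyl(dimethyl)silyl]oxy}-6,8a-dimethyl-3-(propan-2-yl)-1,2,3,3a,4,5,8,8a-octahydroazulen-3-ol
Product: 12 (3R,3aS,4S,8aR)-6,8a-dimethyl-3-(propan-2-yl)-1,2,3,3a,4,5,8,8a-octahydroazulene-3,4-diol (jaeschkeanadiol)
Conditions: TBAF, THF, rt → 45 °C
Reagents that add atoms: none
Why: Fluoride-induced cleavage of a silyl ether, driven by Si–F bond formation; alkene and tertiary alcohol are inert. Compound 12 is a known natural diol, so the four stereocentres made so far can be checked against it at this point.

Step 9
Reactants: 12 (3R,3aS,4S,8aR)-6,8a-dimethyl-3-(propan-2-yl)-1,2,3,3a,4,5,8,8a-octahydroazulene-3,4-diol; 13 4-(benzyloxy)benzoyl chloride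
Product: 14 (3R,3aS,4S,8aR)-3-hydroxy-6,8a-dimethyl-3-(propan-2-yl)-1,2,3,3a,4,5,8,8a-octahydroazulen-4-yl 4-(benzyloxy)benzoate
Conditions: DMAP, Et3N, CH2Cl2, 0 °C → rt
Reagents that add atoms: none
Why: DMAP-catalysed acylation with an acid chloride; the secondary C6 hydroxyl reacts while the tertiary C4 hydroxyl next to the isopropyl group is left. The benzyl ether keeps the phenol from self-acylation and from the peracid of step 10.

Step 10
Reactants: 14 (3R,3aS,4S,8aR)-3-hydroxy-6,8a-dimethyl-3-(propan-2-yl)-1,2,3,3a,4,5,8,8a-octahydroazulen-4-yl 4-(benzyloxy)benzoate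
Product: 15 (3R,3aS,4S,6R,7S,8aR)-6,7-epoxy-3-hydroxy-6,8a-dimethyl-3-(propan-2-yl)decahydroazulen-4-yl 4-(benzyloxy)benzoate (epoxide oxygen on the face of H-3a, away from the 8a-methyl group)
Conditions: mCPBA, NaHCO3, CH2Cl2, 0 °C
Reagents that add atoms: 3-chloroperbenzoic acid (mCPBA), O=C(OO)c1cccc(Cl)c1
Why: Prilezhaev epoxidation of the only alkene; the peracid should approach the face of ring B that carries H-5, because the axial angular methyl group screens the other face and the C6 ester is equatorial. This sets C9 and prepares the inversion at C8; the bicarbonate keeps the acid by-product from opening the epoxide.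

Step 11
Reactants: 15 (3R,3aS,4S,6R,7S,8aR)-6,7-epoxy-3-hydroxy-6,8a-dimethyl-3-(propan-2-yl)decahydroazulen-4-yl 4-(benzyloxy)benzoate
Product: 16 (3R,3aS,4S,6S,7S,8aR)-3,6,7-trihydroxy-6,8a-dimethyl-3-(propan-2-yl)decahydroazulen-4-yl 4-(benzyloxy)benzoate
Conditions: HClO4 (aq., cat.), THF/H2O, 0 °C → rt
Reagents that add atoms: water, O
Why: Acid-catalysed epoxide hydrolysis; water opens the protonated epoxide at the tertiary carbon C8, which carries most of the positive charge, with inversion, so the C8 hydroxyl ends on the face of the angular methyl and the C9 hydroxyl keeps its place, giving the trans-diol of 17. The C6 ester lies on the same face as the epoxide oxygen and cannot take part from the rear.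

Step 12
Reactants: 16 (3R,3aS,4S,6S,7S,8aR)-3,6,7-trihydroxy-6,8a-dimethyl-3-(propan-2-yl)decahydroazulen-4-yl 4-(benzyloxy)benzoate
Product: 17 (3R,3aS,4S,6S,7S,8aR)-3,6,7-trihydroxy-6,8a-dimethyl-3-(propan-2-yl)decahydroazulen-4-yl 4-hydroxybenzoate
Conditions: H2 (1 atm), Pd/C, EtOAc, rt
Reagents that add atoms: none
Why: Hydrogenolysis of a benzyl aryl ether over palladium on carbon; the neutral conditions leave the hindered ester, the three hydroxyl groups and all stereocentres untouched, and no other reducible group remains.

## Compound list

1 | 2-(bromomethyl)-1,3-dioxolane | BrCC1OCCO1 | starting material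
2 | (1,3-dioxolan-2-ylmethyl)magnesium bromide | Br[Mg]CC1OCCO1 | intermediate
3 | ethyl 2-(2-methyl-1,3-dioxolan-2-yl)acetate | CCOC(=O)CC1(C)OCCO1 | starting material
4 | 2-(2-methyl-1,3-dioxolan-2-yl)acetaldehyde | CC1(CC=O)OCCO1 | intermediate
5 | 3-methylcyclopent-2-en-1-one | CC1=CC(=O)CC1 | starting material
6 | bromo{[(3R)-3-(1,3-dioxolan-2-ylmethyl)-3-methylcyclopent-1-en-1-yl]oxy}magnesium (bromomagnesium enolate, not isolated) | C[C@]1(CC2OCCO2)CCC(O[Mg]Br)=C1 | intermediate
7 | (2S,3R)-3-(1,3-dioxolan-2-ylmethyl)-2-[(1S)-1-hydroxy-2-(2-methyl-1,3-dioxolan-2-yl)ethyl]-3-methylcyclopentan-1-one | O=C1CC[C@](C)(CC2OCCO2)[C@H]1[C@@H](O)CC3(C)OCCO3 | intermediate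
8 | (2S,3R)-2-[(1S)-1-{[tert-butyl(dimethyl)silyl]oxy}-2-(2-methyl-1,3-dioxolan-2-yl)ethyl]-3-(1,3-dioxolan-2-ylmethyl)-3-methylcyclopentan-1-one | O=C1CC[C@](C)(CC2OCCO2)[C@H]1[C@@H](O[Si](C)(C)C(C)(C)C)CC3(C)OCCO3 | intermediate
9 | (1R,2S,3R)-2-[(1S)-1-{[tert-butyl(dimethyl)silyl]oxy}-2-(2-methyl-1,3-dioxolan-2-yl)ethyl]-3-(1,3-dioxolan-2-ylmethyl)-3-methyl-1-(propan-2-yl)cyclopentan-1-ol | CC(C)[C@]1(O)CC[C@](C)(CC2OCCO2)[C@H]1[C@@H](O[Si](C)(C)C(C)(C)C)CC3(C)OCCO3 | intermediate
10 | 2-[(1R,2S,3R)-2-[(1S)-1-{[tert-butyl(dimethyl)silyl]oxy}-3-oxobutyl]-3-hydroxy-1-methyl-3-(propan-2-yl)cyclopentyl]acetaldehyde | CC(C)[C@]1(O)CC[C@](C)(CC=O)[C@H]1[C@@H](O[Si](C)(C)C(C)(C)C)CC(C)=O | intermediate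
11 | (3R,3aS,4S,8aR)-4-{[tert-butyl(dimethyl)silyl]oxy}-6,8a-dimethyl-3-(propan-2-yl)-1,2,3,3a,4,5,8,8a-octahydroazulen-3-ol | CC(C)[C@]1(O)CC[C@]2(C)CC=C(C)C[C@H](O[Si](C)(C)C(C)(C)C)[C@H]21 | intermediate
12 | (3R,3aS,4S,8aR)-6,8a-dimethyl-3-(propan-2-yl)-1,2,3,3a,4,5,8,8a-octahydroazulene-3,4-diol (jaeschkeanadiol) | CC(C)[C@]1(O)CC[C@]2(C)CC=C(C)C[C@H](O)[C@H]21 | intermediate
13 | 4-(benzyloxy)benzoyl chloride | O=C(Cl)c1ccc(OCc2ccccc2)cc1 | starting material
14 | (3R,3aS,4S,8aR)-3-hydroxy-6,8a-dimethyl-3-(propan-2-yl)-1,2,3,3a,4,5,8,8a-octahydroazulen-4-yl 4-(benzyloxy)benzoate | CC(C)[C@]1(O)CC[C@]2(C)CC=C(C)C[C@H](OC(=O)c3ccc(OCc4ccccc4)cc3)[C@H]21 | intermediate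
15 | (3R,3aS,4S,6R,7S,8aR)-6,7-epoxy-3-hydroxy-6,8a-dimethyl-3-(propan-2-yl)decahydroazulen-4-yl 4-(benzyloxy)benzoate | CC(C)[C@]1(O)CC[C@]2(C)C[C@@H]3O[C@]3(C)C[C@H](OC(=O)c4ccc(OCc5ccccc5)cc4)[C@H]21 | intermediate
16 | (3R,3aS,4S,6S,7S,8aR)-3,6,7-trihydroxy-6,8a-dimethyl-3-(propan-2-yl)decahydroazulen-4-yl 4-(benzyloxy)benzoate | CC(C)[C@]1(O)CC[C@]2(C)C[C@H](O)[C@@](C)(O)C[C@H](OC(=O)c3ccc(OCc4ccccc4)cc3)[C@H]21 | intermediate
17 | (3R,3aS,4S,6S,7S,8aR)-3,6,7-trihydroxy-6,8a-dimethyl-3-(propan-2-yl)decahydroazulen-4-yl 4-hydroxybenzoate (1R,4R,5S,6S,8S,9S in the numbering of the text) | CC(C)[C@]1(O)CC[C@]2(C)C[C@H](O)[C@@](C)(O)C[C@H](OC(=O)c3ccc(O)cc3)[C@H]21 | target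

Total step count: 12. Longest linear sequence: 11 steps (step 1, then steps 3 to 12; the branch through step 2 is of the same length).

## Least certain steps

Step 3 (key step). The conjugate addition may lose enantio- and regiocontrol, because reagent 2 arrives in THF and carries two acetal oxygens. Both compete with the chiral ligand and the enone for magnesium and copper, so uncatalysed 1,2-addition or β-elimination of the reagent can take over. The aldol that follows may also show only moderate facial selectivity at C5, since methyl and CH2–acetal do not differ greatly in size. Fallback: the roles of the two C1 substituents are exchanged. Reagent 2 is added 1,2 to commercial 3-ethoxycyclopent-2-en-1-one, and work-up with dilute acid (Stork–Danheiser transposition) gives 3-(1,3-dioxolan-2-ylmethyl)cyclopent-2-en-1-one F1. Copper-catalysed asymmetric conjugate addition of Me3Al (Cu(OTf)2 with a chiral carbene ligand, a combination with direct precedent on 3-alkylcyclopentenones) then creates the same quaternary centre by methyl transfer. The resulting dimethylaluminium enolate F2 is trapped with aldehyde 4, after activation with MeLi if needed. This path sets out from 2 and returns to the route at 7. It also changes the enolate metal, which gives a second chance at the C5 ratio.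

Step 7. The coupling may stop at the pinacol stage, or the β-siloxy group may be eliminated from the C8 ketone on the Lewis-acidic titanium surface. The free tertiary hydroxyl, or its hemiketal with the C8 ketone, can also tie up the reagent. Fallback: from 10, Wittig methylenation of both the aldehyde and the methyl ketone (Ph3P=CH2, THF, with one extra equivalent for the hydroxyl) gives (1R,2S,3R)-2-[(1S)-1-{[tert-butyl(dimethyl)silyl]oxy}-3-methylbut-3-en-1-yl]-3-methyl-1-(propan-2-yl)-3-(prop-2-en-1-yl)cyclopentan-1-ol F3. Ring-closing metathesis with second-generation Grubbs catalyst in CH2Cl2 at reflux then closes the same trisubstituted C8=C9 alkene with loss of ethene and returns to the route at 11.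

Step 5. Enolisation or β-hydride reduction of the α,α′-branched ketone may compete with addition of the bulky secondary nucleophile, and the facial selectivity may suffer if the reaction has to be forced. Fallback: from 8, the smaller, non-reducing isopropenyl nucleophile (isopropenylmagnesium bromide, CeCl3, THF, −78 °C) is added to give (1S,2S,3R)-2-[(1S)-1-{[tert-butyl(dimethyl)silyl]oxy}-2-(2-methyl-1,3-dioxolan-2-yl)ethyl]-3-(1,3-dioxolan-2-ylmethyl)-3-methyl-1-(prop-1-en-2-yl)cyclopentan-1-ol F4. Hydrogenation of its 1,1-disubstituted alkene (H2, PtO2, EtOAc) returns to the route at 9.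

Step 10. Facial selectivity may be poor if the aroyloxy group at C6, which sits on the face that the peracid should use, hinders approach more than expected. Fallback: the order of acylation and epoxidation is reversed so that the free homoallylic C6 hydroxyl can direct the oxidant to its own face. From 12, VO(acac)2 and tert-butyl hydroperoxide in CH2Cl2 give (3R,3aS,4S,6R,7S,8aR)-6,7-epoxy-6,8a-dimethyl-3-(propan-2-yl)decahydroazulene-3,4-diol F5. Acylation of its secondary hydroxyl with 13 under the conditions of step 9 returns to the route at 15.

Step 11. The opening may run through an open tertiary cation, which can lose a proton to give an allylic alcohol or lose the inversion at C8. The aqueous mineral acid may also dehydrate the C4 carbinol. Fallback: the opening is done in two stages without mineral acid. From 15, buffered formic acid (HCO2H, HCO2Na, 0 °C), in which the nucleophile is the solvent, gives (3R,3aS,4S,6S,7S,8aR)-6-(formyloxy)-3,7-dihydroxy-6,8a-dimethyl-3-(propan-2-yl)decahydroazulen-4-yl 4-(benzyloxy)benzoate F6. Mild methanolysis (KHCO3, MeOH, 0 °C) removes the formate, and any formate that has migrated or formed on another hydroxyl, far faster than the hindered aryl ester, and returns to the route at 16.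

## Further compounds

F1 | step 3 | 3-(1,3-dioxolan-2-ylmethyl)cyclopent-2-en-1-one | O=C1C=C(CC2OCCO2)CC1
F2 | step 3 | {[(3R)-3-(1,3-dioxolan-2-ylmethyl)-3-methylcyclopent-1-en-1-yl]oxy}dimethylaluminium | C[C@]1(CC2OCCO2)CCC(O[Al](C)C)=C1
F3 | step 7 | (1R,2S,3R)-2-[(1S)-1-{[tert-butyl(dimethyl)silyl]oxy}-3-methylbut-3-en-1-yl]-3-methyl-1-(propan-2-yl)-3-(prop-2-en-1-yl)cyclopentan-1-ol | CC(C)[C@]1(O)CC[C@](C)(CC=C)[C@H]1[C@@H](O[Si](C)(C)C(C)(C)C)CC(C)=C
F4 | step 5 | (1S,2S,3R)-2-[(1S)-1-{[tert-butyl(dimethyl)silyl]oxy}-2-(2-methyl-1,3-dioxolan-2-yl)ethyl]-3-(1,3-dioxolan-2-ylmethyl)-3-methyl-1-(prop-1-en-2-yl)cyclopentan-1-ol | C=C(C)[C@]1(O)CC[C@](C)(CC2OCCO2)[C@H]1[C@@H](O[Si](C)(C)C(C)(C)C)CC3(C)OCCO3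
F5 | step 10 | (3R,3aS,4S,6R,7S,8aR)-6,7-epoxy-6,8a-dimethyl-3-(propan-2-yl)decahydroazulene-3,4-diol | CC(C)[C@]1(O)CC[C@]2(C)C[C@@H]3O[C@]3(C)C[C@H](O)[C@H]21
F6 | step 11 | (3R,3aS,4S,6S,7S,8aR)-6-(formyloxy)-3,7-dihydroxy-6,8a-dimethyl-3-(propan-2-yl)decahydroazulen-4-yl 4-(benzyloxy)benzoate | CC(C)[C@]1(O)CC[C@]2(C)C[C@H](O)[C@@](C)(OC=O)C[C@H](OC(=O)c3ccc(OCc4ccccc4)cc3)[C@H]21
A1 | alternative 1 | methyl 6,9-bis{[tert-butyl(dimethyl)silyl]oxy}-1-methyl-4-(propan-2-yl)-4-[(triethylsilyl)oxy]bicyclo[5.3.0]deca-5,8-diene-8-carboxylate (target numbering, C1 and C4 as in 17) | CC(C)[C@]1(O[Si](CC)(CC)CC)CC[C@]2(C)CC(O[Si](C)(C)C(C)(C)C)=C(C(=O)OC)CC(O[Si](C)(C)C(C)(C)C)=C21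
A2 | alternative 1 | (R)-2-(1-{[tert-butyl(dimethyl)silyl]oxy}ethenyl)-3-methyl-1-(propan-2-yl)-1-[(triethylsilyl)oxy]cyclopent-2-ene | CC(C)[C@]1(O[Si](CC)(CC)CC)CCC(C)=C1C(=C)O[Si](C)(C)C(C)(C)C
A3 | alternative 1 | methyl 3-{[tert-butyl(dimethyl)silyl]oxy}-2-diazobut-3-enoate | C=C(O[Si](C)(C)C(C)(C)C)C(=[N+]=[N-])C(=O)OC
A4 | alternative 2 | trans-fused 4-hydroxy-1-methyl-4-(propan-2-yl)bicyclo[5.3.0]decan-6-one (target numbering, C1, C4 and C5 as in 17) | CC(C)[C@]1(O)CC[C@]2(C)CCCCC(=O)[C@H]21
A5 | alternative 2 | (S)-3-methyl-3-(4-methyl-3-oxopentyl)cycloheptan-1-one | CC(C)C(=O)CC[C@]1(C)CCCCC(=O)C1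
A6 | alternative 3 | 9-{[tert-butyl(dimethyl)silyl]oxy}-1,8-dimethylbicyclo[5.3.0]deca-5,9-dien-4-one (target numbering, configuration as drawn) | O=C1CC[C@]2(C)C=C(O[Si](C)(C)C(C)(C)C)[C@H](C)CC=C21
A7 | alternative 3 | (E)-7-(1-{[tert-butyl(dimethyl)silyl]oxy}-2-methylcyclopropyl)-6-methylhept-6-en-1-yn-3-one (methyl cis to the siloxy group) | C#CC(=O)CC/C(C)=C/[C@]1(O[Si](C)(C)C(C)(C)C)C[C@H]1C
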